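Ring B is cut at C9–C10. The C8=C17 methylene, lying next to the C9 stereocentre and the quaternary C10 at the cis junction of rings A and B, marks where a 2-substituted allylsilane has attacked an enone β-carbon through its γ-carbon. One Lewis-acid step therefore closes ring B, fixes C9 and C10 and unveils the methylene. Its substrate is a ring A 3-methylcyclohex-2-enone (C2 ketone, C1=C10) carrying the C3 silyl ether, the C4 methyl and methyl ester, and on C5 a (Z)-allylsilane chain that ends in a C12 chloride, a latent iodide for the late diene coupling.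

Key step: step 17

Remark: ring carbons carry labdane numbers throughout (ring A = C1–C5 and C10, C19 = carboxyl carbon on C4, C17 = methylene carbon on C8); "cis" and "trans" at C3 and C5 refer to the C4 methyl and the C4 carboxyl carbon.
Assumption: in step 8 the methyl group is taken to enter the potassium amide enolate on the face remote from the chelated methoxymethyl arm of the (S)-auxiliary, which gives the C4 configuration drawn; if the sense proved opposite, the (R)-auxiliary would be used.

Step 1
Reactants: 1 hex-3-yne-1,6-diol
Product: 2 6-(tert-butyldimethylsilyloxy)hex-3-yn-1-ol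
Conditions: NaH (1.0 equiv), THF, 0 °C to rt; TBSCl (1.0 equiv)
Reagents that add atoms: tert-butyldimethylsilyl chloride (CC(C)(C)[Si](C)(C)Cl)
Why: Monosilylation of a symmetrical diol through its sparingly soluble monosodium alkoxide should mask one hydroxyl (the future C6 oxygen) and leave the other free for ring formation.

Step 2
Reactants: 2 6-(tert-butyldimethylsilyloxy)hex-3-yn-1-ol
Product: 3 5-[2-(tert-butyldimethylsilyloxy)ethyl]-2,3-dihydrofuran
Conditions: PdCl2(PhCN)2 (2 mol%), Et2O, rt; Et3N quench
Reagents that add atoms: none
Why: Divalent palladium activates the alkyne for 5-endo-dig attack by the homopropargylic hydroxyl (alkynol cycloisomerisation), giving a cyclic enol ether whose ring holds the future C11 carbon cis to the ring oxygen on the C8=C9 double bond.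

Step 3
Reactants: 3 5-[2-(tert-butyldimethylsilyloxy)ethyl]-2,3-dihydrofuran; 4 (trimethylsilyl)methylmagnesium chloride
Product: 5 (Z)-6-(tert-butyldimethylsilyloxy)-4-[(trimethylsilyl)methyl]hex-3-en-1-ol
Conditions: 4 (3 equiv), NiCl2(PPh3)2 (5 mol%), PhMe, reflux; aq. NH4Cl
Reagents that add atoms: none
Why: Nickel-catalysed Kumada-type coupling of a cyclic enol ether: zerovalent nickel inserts into the vinylic C–O bond and the silylmethyl group (no β-hydrogen) replaces oxygen with retention, so CH2SiMe3 ends cis to the C11–C12 arm, which is the (Z)-allylsilane, and the C12 hydroxyl is set free.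

Step 4
Reactants: 5 (Z)-6-(tert-butyldimethylsilyloxy)-4-[(trimethylsilyl)methyl]hex-3-en-1-ol
Product: 6 (Z)-tert-butyl{6-chloro-3-[(trimethylsilyl)methyl]hex-3-enyloxy}dimethylsilane
Conditions: PPh3, CCl4, CH2Cl2, 40 °C
Reagents that add atoms: carbon tetrachloride (ClC(Cl)(Cl)Cl)
Why: Appel chlorination under neutral conditions spares the allylsilane and the silyl ether and installs the C12 chloride, which is inert to every later reagent until it is exchanged for iodide in step 21.

Step 5
Reactants: 6 (Z)-tert-butyl{6-chloro-3-[(trimethylsilyl)methyl]hex-3-enyloxy}dimethylsilane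
Product: 7 (Z)-6-chloro-3-[(trimethylsilyl)methyl]hex-3-en-1-ol
Conditions: TBAF, AcOH, THF, 0 °C
Reagents that add atoms: none
Why: Buffered fluoride cleavage of the primary silyl ether frees the C6 hydroxyl without touching the allylsilane or the primary chloride.

Step 6
Reactants: 7 (Z)-6-chloro-3-[(trimethylsilyl)methyl]hex-3-en-1-ol
Product: 8 (Z)-[5-chloro-2-(2-iodoethyl)pent-2-enyl]trimethylsilane
Conditions: PPh3, I2, imidazole, CH2Cl2, 0 °C (iodine pre-complexed with the phosphine)
Reagents that add atoms: iodine (II)
Why: Appel-type iodination of the primary alcohol gives the C6 iodide needed for selective magnesium insertion in the presence of the C12 chloride.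

Step 7
Reactants: 9 2-methoxy-5-methylbenzoic acid; 10 (S)-2-(methoxymethyl)pyrrolidine
Product: 12 (S)-(2-methoxy-5-methylphenyl)[2-(methoxymethyl)pyrrolidin-1-yl]methanone, via acid chloride 11 (not isolated)
Conditions: (COCl)2, DMF (cat.), CH2Cl2, 0 °C to rt; then 10, Et3N, CH2Cl2, 0 °C
Reagents that add atoms: none
Why: Acyl chloride formation followed by Schotten–Baumann-type amidation attaches the chiral auxiliary that will control C4.

Step 8
Reactants: 12 (S)-(2-methoxy-5-methylphenyl)[2-(methoxymethyl)pyrrolidin-1-yl]methanone
Product: 14 ring A diene amide, via potassium enolate 13 (not isolated)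
Conditions: K, NH3(l), THF, t-BuOH (1 equiv), −78 °C; piperylene; then MeI, −78 °C
Reagents that add atoms: iodomethane (CI)
Why: Asymmetric Birch reduction–alkylation of a chiral 2-methoxybenzamide: the chelated amide enolate is methylated on the face remote from the methoxymethyl arm, which sets the quaternary C4 and leaves the C2=C3 methyl enol ether and the C5=C10 alkene.

Step 9
Reactants: 14 ring A diene amide
Product: 15 ring A dienone amide
Conditions: (C5H5NH)2Cr2O7, t-BuOOH, Celite, PhH, rt
Reagents that add atoms: tert-butyl hydroperoxide (CC(C)(C)OO)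
Why: Chromium-mediated oxidation of the doubly allylic C1 methylene is the standard way from Birch 1,4-dienes to cross-conjugated cyclohexa-2,5-dienones and should tolerate the enol ether and the amide.

Step 10
Reactants: 8 (Z)-[5-chloro-2-(2-iodoethyl)pent-2-enyl]trimethylsilane; 15 ring A dienone amide
Product: 18 C5-alkylated vinylogous ester ketone, via chain Grignard reagent 16 (not isolated), via silyl enol ether 17 (not isolated)
Conditions: 8, Mg, Et2O, rt; then CuBr·SMe2 (10 mol%), Me3SiCl, HMPA, THF, −78 °C, 15; 0.5 M HCl work-up
Reagents that add atoms: none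
Why: Copper-catalysed, silyl-chloride-accelerated conjugate addition of the Grignard reagent goes to C5, the β-carbon of the only true enone half of the planar dienone (the C3 side is a deactivated vinylogous ester), and the nucleophile should enter anti to the bulky C4 carboxamide so that C5–C6 is cis to the C4 methyl; the transient C10 centre is removed in step 12.

Step 11
Reactants: 18 C5-alkylated vinylogous ester ketone
Product: 20 C3 enone amide, via allylic alcohol 19 (not isolated)
Conditions: i-Bu2AlH, CH2Cl2, −78 °C; then 1 M HCl, THF, 0 °C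
Reagents that add atoms: water (O)
Why: Stork–Danheiser transposition: 1,2-reduction of the vinylogous ester carbonyl and brief acid hydrolysis with loss of water and methanol move the carbonyl to C3, under conditions that alkyl-tethered allylsilanes of this kind tolerate.

Step 12
Reactants: 20 C3 enone amide
Product: 22 C2 triethylsilyloxy C3 ketone, via hydroxy ketone 21 (not isolated)
Conditions: LiN(iPr)2, THF–HMPA, −78 °C; 2-(phenylsulfonyl)-3-phenyloxaziridine; then Et3SiCl, −78 to 0 °C
Reagents that add atoms: 2-(phenylsulfonyl)-3-phenyloxaziridine (O=S(=O)(N1OC1c1ccccc1)c1ccccc1); triethylsilyl chloride (CC[Si](CC)(CC)Cl)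
Why: With no α′-hydrogen available, base removes the γ-hydrogen at C10 to give the linear dienolate, which the oxaziridine hydroxylates at its α-carbon C2 (Davis oxidation) while the alkene moves to C1=C10, and the alkoxide is silylated in the same flask; the C2 configuration is irrelevant because C2 becomes a ketone.

Step 13
Reactants: 22 C2 triethylsilyloxy C3 ketone
Product: 24 C2,C3 diol, via silyl ether alcohol 23 (not isolated)
Conditions: Zn(BH4)2, Et2O, −20 °C; aq. NH4Cl; then TBAF, THF, 0 °C
Reagents that add atoms: none
Why: Chelation-controlled reduction: zinc held between the C3 ketone and the amide carbonyl keeps the carboxamide in the carbonyl plane and the C4 methyl pseudo-axial, so hydride is delivered anti to that methyl and the C3 hydroxyl ends trans to the carboxamide; fluoride then removes the labile triethylsilyl group.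

Step 14
Reactants: 24 C2,C3 diol
Product: 25 C3 hydroxy C2 enone amide
Conditions: MnO2, CH2Cl2, rt
Reagents that add atoms: none
Why: MnO2 oxidises only the allylic C2 alcohol and leaves the saturated neopentyl C3 alcohol, so the conjugated C2 enone appears without any reagent that would attack the allylsilane.

Step 15
Reactants: 25 C3 hydroxy C2 enone amide
Product: 26 C3 silyloxy C2 enone amide
Conditions: TBSOTf, 2,6-lutidine (excess), CH2Cl2, −78 °C
Reagents that add atoms: tert-butyldimethylsilyl trifluoromethanesulfonate (CC(C)(C)[Si](C)(C)OS(=O)(=O)C(F)(F)F)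
Why: Silyl triflate silylation of the hindered C3 hydroxyl, buffered by excess lutidine at low temperature so that the reagent cannot trigger ring closure.

Step 16
Reactants: 26 C3 silyloxy C2 enone amide
Product: 28 key precursor enone methyl ester, via imidate salt 27 (not isolated)
Conditions: Me3OBF4, 2,6-di-tert-butylpyridine, CH2Cl2, rt; then aq. NaH2PO4 (pH 5), THF; NaHCO3 wash
Reagents that add atoms: trimethyloxonium tetrafluoroborate (C[O+](C)C.F[B-](F)(F)F); water (O)
Why: O-Methylation of the tertiary amide gives an imidate salt whose mildly acidic hydrolysis expels the protonated pyrrolidine, which turns the hindered amide into the methyl ester without harming enone, silyl ether or allylsilane and returns the auxiliary.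

Step 17
Reactants: 28 key precursor enone methyl ester
Product: 29 cis-decalin C2 ketone
Conditions: TiCl4 (1.1 equiv), CH2Cl2, −78 °C; H2O quench
Reagents that add atoms: none
Why: Coordination of TiCl4 to the C2 carbonyl makes C10 electrophilic; C9, the γ-carbon of the allylsilane, bonds to it with silicon antiperiplanar to the new bond, and the β-silyl carbocation at C8 collapses by loss of Me3SiCl to the C8=C17 double bond, leaving a titanium enolate that is protonated on work-up. The closest known reaction type is the intramolecular Hosomi–Sakurai conjugate addition of allylsilanes to 4-tethered 3-methylcyclohex-2-enones, which gives cis-fused bicycles with an angular methyl group. Ring B closes as a six-membered ring, exo with respect to the enone double bond and endo with respect to the allylsilane double bond (C8 and C9 both become ring atoms), through a chair-like transition state. C10 is fixed by C5, because the three-atom tether C6–C7–C8 can deliver C9 only to the enone face on which it is attached, so the C10 methyl and the C5 hydrogen end syn (cis fusion). C9 is fixed by the (Z) double bond, because in the chair the C9 substituent trans to C7, here C11, is forced pseudo-equatorial and is therefore cis to the axial C10 methyl. The step needs conjugate over direct addition and C–C bond formation over protodesilylation, which the strain of any 1,2-closure, the high nucleophilicity of the 2,2-disubstituted allylsilane and dry, low-temperature conditions should secure.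

Step 18
Reactants: 29 cis-decalin C2 ketone
Product: 30 C2 alcohol
Conditions: NaBH4, MeOH, 0 °C
Reagents that add atoms: none
Why: Borohydride reduction of the C2 ketone (either C2 epimer serves) prepares the deoxygenation, and the hindered ester, the chloride and the silyl ether are inert.

Step 19
Reactants: 30 C2 alcohol
Product: 31 C2 phenyl thionocarbonate
Conditions: PhOC(S)Cl, pyridine, DMAP (cat.), CH2Cl2, rt
Reagents that add atoms: O-phenyl chlorothionoformate (S=C(Cl)Oc1ccccc1)
Why: Acylation of the secondary alcohol under nucleophilic catalysis without strong base avoids 1,2-migration of the neighbouring silyl group.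

Step 20
Reactants: 31 C2 phenyl thionocarbonate
Product: 32 C12 chloride decalin
Conditions: Bu3SnH, AIBN (cat.), PhMe, 90 °C
Reagents that add atoms: none
Why: Barton–McCombie deoxygenation: the C2 radical is reduced by the stannane, a β-silyloxy radical does not fragment, attack on C8 is geometrically excluded in the chair cis-decalin and the primary chloride reacts far more slowly than the thionocarbonate.

Step 21
Reactants: 32 C12 chloride decalin
Product: 33 C12 iodide decalin
Conditions: NaI, butan-2-one, 80 °C
Reagents that add atoms: sodium iodide ([Na+].[I-])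
Why: Finkelstein exchange of the primary chloride, driven by precipitation of NaCl, unmasks the iodide for coupling.

Step 22
Reactants: 34 2-chlorobuta-1,3-diene
Product: 35 buta-1,3-dien-2-ylmagnesium chloride
Conditions: Mg, ZnCl2 (cat.), THF, reflux; used as solution
Reagents that add atoms: magnesium ([Mg])
Why: Zinc-chloride-promoted magnesium insertion into the vinylic C–Cl bond gives the 2-butadienyl Grignard reagent, which is used at once.

Step 23
Reactants: 33 C12 iodide decalin; 35 buta-1,3-dien-2-ylmagnesium chloride
Product: 36 triene silyl ether methyl ester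
Conditions: Li2CuCl4 (3 mol%), THF, −10 to 0 °C
Reagents that add atoms: none
Why: Copper-catalysed sp3–sp2 Grignard cross-coupling of the primary iodide forms C12–C13 and installs the 2-substituted butadiene, while the neopentyl-type methyl ester is too hindered to compete at low temperature.

Step 24
Reactants: 36 triene silyl ether methyl ester
Product: 37 triene silyl ether acid
Conditions: n-PrSLi, HMPA, rt; then cold 0.1 M HCl
Reagents that add atoms: none
Why: Thiolate SN2 demethylation at the methyl carbon cleaves the hindered ester without acid or hydroxide, which spares the diene, the methylene and the silyl ether.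

Step 25
Reactants: 37 triene silyl ether acid
Product: 38 hydroxy acid
Conditions: TBAF, THF, 50 °C
Reagents that add atoms: none
Why: Fluoride cleavage of the hindered secondary silyl ether is chosen over acid because of the acid-sensitive diene.

Step 26
Reactants: 38 hydroxy acid
Product: 40 target CNP0243981.1, via mixed anhydride 39 (not isolated)
Conditions: Ac2O, DMAP, pyridine, rt; then H2O, THF
Reagents that add atoms: acetic anhydride (CC(=O)OC(C)=O)
Why: DMAP-catalysed acetylation esterifies the C3 hydroxyl, and the mixed anhydride formed at the carboxyl group is hydrolysed on aqueous work-up, leaving the acetoxy acid with all stereocentres untouched.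

Compound list
1 | hex-3-yne-1,6-diol | OCCC#CCCO | starting material
2 | 6-(tert-butyldimethylsilyloxy)hex-3-yn-1-ol | OCCC#CCCO[Si](C)(C)C(C)(C)C | intermediate
3 | 5-[2-(tert-butyldimethylsilyloxy)ethyl]-2,3-dihydrofuran | CC(C)(C)[Si](C)(C)OCCC1=CCCO1 | intermediate
4 | (trimethylsilyl)methylmagnesium chloride | C[Si](C)(C)C[Mg]Cl | starting material
5 | (Z)-6-(tert-butyldimethylsilyloxy)-4-[(trimethylsilyl)methyl]hex-3-en-1-ol; CH2SiMe3 cis to the hydroxyethyl (C11–C12) arm | C[Si](C)(C)C/C(=C\CCO)CCO[Si](C)(C)C(C)(C)C | intermediate
6 | (Z)-tert-butyl{6-chloro-3-[(trimethylsilyl)methyl]hex-3-enyloxy}dimethylsilane | C[Si](C)(C)C/C(=C\CCCl)CCO[Si](C)(C)C(C)(C)C | intermediate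
7 | (Z)-6-chloro-3-[(trimethylsilyl)methyl]hex-3-en-1-ol | C[Si](C)(C)C/C(=C\CCCl)CCO | intermediate
8 | (Z)-[5-chloro-2-(2-iodoethyl)pent-2-enyl]trimethylsilane; chain iodide with C6 iodide and C12 chloride | C[Si](C)(C)C/C(=C\CCCl)CCI | intermediate
9 | 2-methoxy-5-methylbenzoic acid | COc1ccc(C)cc1C(=O)O | starting material
10 | (S)-2-(methoxymethyl)pyrrolidine | COC[C@@H]1CCCN1 | starting material
11 | 2-methoxy-5-methylbenzoyl chloride | COc1ccc(C)cc1C(=O)Cl | intermediate
12 | (S)-(2-methoxy-5-methylphenyl)[2-(methoxymethyl)pyrrolidin-1-yl]methanone | COC[C@@H]1CCCN1C(=O)c1cc(C)ccc1OC | intermediate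
13 | potassium amide enolate of the 1,4-dihydro benzamide (exocyclic C4=C19 enolate) | COC[C@@H]1CCCN1C([O-])=C1C=C(C)CC=C1OC.[K+] | intermediate
14 | [(1R)-2-methoxy-1,5-dimethylcyclohexa-2,5-dien-1-yl][(2S)-2-(methoxymethyl)pyrrolidin-1-yl]methanone; ring A diene amide with quaternary C4, C3(OMe)=C2 and C10(Me)=C5 | COC[C@@H]1CCCN1C(=O)[C@]2(C)C=C(C)CC=C2OC | intermediate
15 | ring A dienone amide: 14 with C1 as ketone, cross-conjugated with C2=C3(OMe) and C10(Me)=C5, C4 unchanged | COC[C@@H]1CCCN1C(=O)[C@]2(C)C=C(C)C(=O)C=C2OC | intermediate
16 | chain Grignard reagent from 8 (C6–MgI) | C[Si](C)(C)C/C(=C\CCCl)CC[Mg]I | intermediate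
17 | trimethylsilyl enol ether of 18 (C1(OSiMe3)=C10) | C[Si](C)(C)C/C(=C\CCCl)CC[C@H]1C(C)=C(O[Si](C)(C)C)C=C(OC)[C@]1(C)C(=O)N2CCC[C@H]2COC | intermediate
18 | vinylogous ester ketone: C1 ketone, C2=C3(OMe), C5 chain cis to the C4 methyl and trans to the carboxamide, C10 as epimer mixture | C[Si](C)(C)C/C(=C\CCCl)CC[C@H]1C(C)C(=O)C=C(OC)[C@]1(C)C(=O)N2CCC[C@H]2COC | intermediate
19 | allylic alcohol from 18 (C1 hydroxyl, epimer mixture) | C[Si](C)(C)C/C(=C\CCCl)CC[C@H]1C(C)C(O)C=C(OC)[C@]1(C)C(=O)N2CCC[C@H]2COC | intermediate
20 | C3 enone amide: C3 ketone conjugated with C1=C2, C10 H/Me epimers, C4 and C5 as in 18 | C[Si](C)(C)C/C(=C\CCCl)CC[C@H]1C(C)C=CC(=O)[C@]1(C)C(=O)N2CCC[C@H]2COC | intermediate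
21 | hydroxy ketone: C3 ketone, C2 hydroxyl (epimer mixture), C1=C10(Me) | C[Si](C)(C)C/C(=C\CCCl)CC[C@H]1C(C)=CC(O)C(=O)[C@]1(C)C(=O)N2CCC[C@H]2COC | intermediate
22 | triethylsilyl ether of 21 at C2 | C[Si](C)(C)C/C(=C\CCCl)CC[C@H]1C(C)=CC(O[Si](CC)(CC)CC)C(=O)[C@]1(C)C(=O)N2CCC[C@H]2COC | intermediate
23 | C3 alcohol with C2 triethylsilyl ether; C3 hydroxyl trans to the carboxamide and cis to the C4 methyl | C[Si](C)(C)C/C(=C\CCCl)CC[C@H]1C(C)=CC(O[Si](CC)(CC)CC)[C@@H](O)[C@]1(C)C(=O)N2CCC[C@H]2COC | intermediate
24 | C2,C3 diol (C2 epimers), C3 hydroxyl trans to the carboxamide, C1=C10(Me) | C[Si](C)(C)C/C(=C\CCCl)CC[C@H]1C(C)=CC(O)[C@@H](O)[C@]1(C)C(=O)N2CCC[C@H]2COC | intermediate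
25 | α′-hydroxy enone amide: C2 ketone conjugated with C1=C10(Me), C3 hydroxyl trans to the carboxamide | C[Si](C)(C)C/C(=C\CCCl)CC[C@H]1C(C)=CC(=O)[C@@H](O)[C@]1(C)C(=O)N2CCC[C@H]2COC | intermediate
26 | tert-butyldimethylsilyl ether of 25 at C3 | C[Si](C)(C)C/C(=C\CCCl)CC[C@H]1C(C)=CC(=O)[C@@H](O[Si](C)(C)C(C)(C)C)[C@]1(C)C(=O)N2CCC[C@H]2COC | intermediate
27 | O-methyl imidate tetrafluoroborate of 26 | C[Si](C)(C)C/C(=C\CCCl)CC[C@H]1C(C)=CC(=O)[C@@H](O[Si](C)(C)C(C)(C)C)[C@]1(C)C(OC)=[N+]2CCC[C@H]2COC.F[B-](F)(F)F | intermediate
28 | key precursor: ring A 3-methylcyclohex-2-enone (C2 ketone, C1=C10) with C3 OTBS and C5 (Z)-allylsilane chain both cis to the C4 methyl, C4 methyl ester, C12 chloride | C[Si](C)(C)C/C(=C\CCCl)CC[C@H]1C(C)=CC(=O)[C@@H](O[Si](C)(C)C(C)(C)C)[C@]1(C)C(=O)OC | intermediate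
29 | cis-fused decalin: C2 ketone, C3 OTBS, C4 methyl ester, C8=C17 methylene, C9 chloroethyl cis to the C10 methyl | ClCC[C@H]1C(=C)CC[C@H]2[C@]1(C)CC(=O)[C@@H](O[Si](C)(C)C(C)(C)C)[C@]2(C)C(=O)OC | intermediate
30 | C2 alcohol of 29 (epimer mixture) | ClCC[C@H]1C(=C)CC[C@H]2[C@]1(C)CC(O)[C@@H](O[Si](C)(C)C(C)(C)C)[C@]2(C)C(=O)OC | intermediate
31 | C2 O-phenyl thionocarbonate of 30 | ClCC[C@H]1C(=C)CC[C@H]2[C@]1(C)CC(OC(=S)Oc3ccccc3)[C@@H](O[Si](C)(C)C(C)(C)C)[C@]2(C)C(=O)OC | intermediate
32 | C2-deoxygenated decalin with C12 chloride | ClCC[C@H]1C(=C)CC[C@H]2[C@]1(C)CC[C@@H](O[Si](C)(C)C(C)(C)C)[C@]2(C)C(=O)OC | intermediate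
33 | C12 iodide | ICC[C@H]1C(=C)CC[C@H]2[C@]1(C)CC[C@@H](O[Si](C)(C)C(C)(C)C)[C@]2(C)C(=O)OC | intermediate
34 | 2-chlorobuta-1,3-diene (chloroprene, stabilised solution) | C=CC(Cl)=C | starting material
35 | buta-1,3-dien-2-ylmagnesium chloride | C=CC(=C)[Mg]Cl | intermediate
36 | methyl 3-(tert-butyldimethylsilyloxy)labda-8(17),13(16),14-trien-19-oate, configured as the target | C=CC(=C)CC[C@H]1C(=C)CC[C@H]2[C@]1(C)CC[C@@H](O[Si](C)(C)C(C)(C)C)[C@]2(C)C(=O)OC | intermediate
37 | corresponding carboxylic acid | C=CC(=C)CC[C@H]1C(=C)CC[C@H]2[C@]1(C)CC[C@@H](O[Si](C)(C)C(C)(C)C)[C@]2(C)C(=O)O | intermediate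
38 | 3-hydroxy acid | C=CC(=C)CC[C@H]1C(=C)CC[C@H]2[C@]1(C)CC[C@@H](O)[C@]2(C)C(=O)O | intermediate
39 | mixed acetic anhydride of the 3-acetoxy acid | C=CC(=C)CC[C@H]1C(=C)CC[C@H]2[C@]1(C)CC[C@@H](OC(C)=O)[C@]2(C)C(=O)OC(C)=O | intermediate
40 | CNP0243981.1, 3-acetoxy-labda-8(17),13(16),14-trien-19-oic acid (cis-fused) | C=CC(=C)CC[C@H]1C(=C)CC[C@H]2[C@]1(C)CC[C@@H](OC(C)=O)[C@]2(C)C(=O)O | target

Total step count: 26. Longest linear sequence: 22 steps (steps 1–6, 10–21 and 23–26).

Steps most likely to fail

Step 17. The allylsilane may be protodesilylated by adventitious HCl, or TiCl4 may bind the C2 carbonyl together with the C3 silyloxy oxygen, which can cost the silyl ether or slow C–C bond formation enough for a boat-like pathway to erode the C9 configuration. The fallback sets out from 28 and closes ring B through an oxocarbenium ion instead of a metal-bound enone. MeOSiMe3 with catalytic Me3SiOTf (CH2Cl2, −78 °C) converts the enone into the dimethyl ketal F1. Under the same catalyst F1 ionises to a 2-methoxyallyl cation, which the allylsilane captures at C10 through the same tether and chair (Hosomi–Sakurai reaction of an acetal) to give the methyl enol ether F2. Aqueous oxalic acid hydrolyses F2 to 29, where the route is rejoined.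

Step 10. The conjugate transfer may be slow or misdirected, because the dienone is deactivated by its vinylogous ester half and C5 is flanked by the quaternary C4; direct carbonyl addition or attack at the methoxy-bearing C3 could then compete. The fallback sets out from 8 and 15 and replaces the organocopper step by a Giese radical addition ((Me3Si)3SiH, AIBN, PhH, 80 °C). The primary radical from 8 should add to C5 on the face away from the carboxamide, and the resulting α-keto radical abstracts hydrogen to give 18 directly, where the route is rejoined; no new compound is involved.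

Step 13. Hydride may be delivered to the wrong face if zinc chelation by the carboxamide is not maintained; hydride would then enter anti to the carboxamide and leave the C3 hydroxyl cis to it. The fallback sets out from 21, isolated by omitting Et3SiCl in step 12, and avoids hydride altogether. Mild base (Et3N, MeOH, rt) should isomerise the α-ketol through its enediol (acyloin transposition), driven by conjugation of the new C2 ketone with C1=C10. C3 is then set under thermodynamic control, with the hydroxyl pseudo-equatorial and trans to the carboxamide, giving 25, where the route is rejoined; no new compound is involved.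

Further compounds
F1 | step 17 | dimethyl ketal of 28 at C2 | C[Si](C)(C)C/C(=C\CCCl)CC[C@H]1C(C)=CC(OC)(OC)[C@@H](O[Si](C)(C)C(C)(C)C)[C@]1(C)C(=O)OC
F2 | step 17 | C2 methyl enol ether of 29 (C1=C2) | ClCC[C@H]1C(=C)CC[C@H]2[C@]1(C)C=C(OC)[C@@H](O[Si](C)(C)C(C)(C)C)[C@]2(C)C(=O)OC
F0 | step 10 | none | none
F0 | step 13 | none | none
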